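## Retrosynthetic overview

- The strategy rests on the single stereogenic methine. This C–H carbon is bonded to the carbonyl carbon of the 2-hydroxy-4-methoxyphenyl ketone, to C-3 of the 7-hydroxychromone (a latent nucleophilic enaminone α-carbon) and to the bis(4-hydroxyphenyl)methyl carbon (a latent electrophilic quinone-methide carbon). That is the pattern of a carbene carbon set between a nucleophile and an electrophile.
- Cutting methine–C-3, methine–benzhydryl and chromone O-1–C-2 gives three achiral pieces: an aryl diazomethyl ketone, an o-hydroxyaryl dimethylaminoenone and bis(4-hydroxyphenyl)methanol.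
- All four benzene rings are bought. The only ring formed is the pyranone of the chromone, closed in the same flask as the two C–C bonds under Rh(II)/chiral phosphoric acid catalysis.
- Free dimethylamine would neutralise the chiral acid. It is therefore kept covalently bound during the relay and expelled afterwards with stoichiometric TsOH. The end game is buffered fluoride, then hydrogenolysis.

Key step: step 7

Assumption: the sense of induction of the phosphoric acid cannot be derived from a close analogue. (R)-TRIP is written, and if it favours the (S)-product its enantiomer is used in the same step.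

## Route

**Step 1**
Reactants: 1 2-hydroxy-4-methoxybenzoic acid
Product: 2 triisopropylsilyl 4-methoxy-2-(triisopropylsilyloxy)benzoate
Conditions: TIPSOTf (2.3 equiv), 2,6-lutidine (3 equiv), CH2Cl2, 0 °C → rt
Reagents that add atoms: triisopropylsilyl triflate, CC(C)[Si](C(C)C)(C(C)C)OS(=O)(=O)C(F)(F)F
Why: Exhaustive O-silylation, in which the silyl triflate with a hindered pyridine base is reactive enough for both the carboxylic acid and the hydrogen-bonded ortho phenol, and no other nucleophilic site is present.

**Step 2**
Reactants: 2 triisopropylsilyl 4-methoxy-2-(triisopropylsilyloxy)benzoate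
Product: 3 4-methoxy-2-(triisopropylsilyloxy)benzoyl chloride
Conditions: (COCl)2 (1.3 equiv), DMF (cat.), CH2Cl2, 0 °C → rt; concentrated and used crude
Reagents that add atoms: oxalyl chloride, O=C(Cl)C(=O)Cl
Why: The Vilsmeier chloroiminium salt converts silyl esters into acid chlorides under neutral conditions (the ester silyl group leaves as the chlorosilane and no HCl forms), so the aryl silyl ether should stay in place.

**Step 3**
Reactants: 3 4-methoxy-2-(triisopropylsilyloxy)benzoyl chloride
Product: 4 2-diazo-1-[4-methoxy-2-(triisopropylsilyloxy)phenyl]ethanone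
Conditions: TMSCHN2 (2 equiv, hexanes), MeCN/THF 1:1, 0 °C → rt; Et3N-washed silica
Reagents that add atoms: trimethylsilyldiazomethane, C[Si](C)(C)C=[N+]=[N-]
Why: Acylation of trimethylsilyldiazomethane by an aroyl chloride (the TMSCHN2 variant of the Arndt–Eistert diazoketone synthesis), with chloride removing the C-silyl group; the aroyl chloride cannot form a ketene, and base-washed silica keeps acid away from the ortho-siloxy diazoketone.

**Step 4**
Reactants: 5 2',4'-dihydroxyacetophenone
Product: 6 1-(4-benzyloxy-2-hydroxyphenyl)ethanone
Conditions: BnBr (1.05 equiv), K2CO3 (1.1 equiv), acetone, reflux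
Reagents that add atoms: benzyl bromide, BrCc1ccccc1
Why: Williamson ether synthesis, selective for the 4-hydroxyl because the 2-hydroxyl is hydrogen-bonded to the ketone and is therefore less acidic and less nucleophilic.

**Step 5**
Reactants: 6 1-(4-benzyloxy-2-hydroxyphenyl)ethanone
Product: 7 (E)-1-(4-benzyloxy-2-hydroxyphenyl)-3-(dimethylamino)prop-2-en-1-one
Conditions: DMF-DMA (1.5 equiv), toluene, 90 °C
Reagents that add atoms: N,N-dimethylformamide dimethyl acetal, COC(OC)N(C)C
Why: Condensation of the methyl ketone with the amide acetal is the standard entry to (E)-o-hydroxyaryl enaminones, and the chelated phenol should not be methylated at this temperature.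

**Step 6**
Reactants: 8 4,4'-dihydroxybenzophenone
Product: 9 bis(4-hydroxyphenyl)methanol
Conditions: NaBH4 (2 equiv), EtOH/THF, 0 °C → rt; cold sat. aq. NH4Cl; used at once
Reagents that add atoms: none
Why: Borohydride reduction of a diaryl ketone, in which the low temperature and a cold, near-neutral quench should prevent the doubly activated benzhydrol from ionising to the quinone methide, which would be reduced further or oligomerise.

**Step 7**
Reactants: 4 2-diazo-1-[4-methoxy-2-(triisopropylsilyloxy)phenyl]ethanone; 7 (E)-1-(4-benzyloxy-2-hydroxyphenyl)-3-(dimethylamino)prop-2-en-1-one; 9 bis(4-hydroxyphenyl)methanol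
Product: 13 (R)-7-benzyloxy-3-{1,1-bis(4-hydroxyphenyl)-3-[4-methoxy-2-(triisopropylsilyloxy)phenyl]-3-oxopropan-2-yl}chromen-4-one, via quinone methide 10 (not isolated), via iminium enolate 11 (not isolated), via 2-aminochromanone 12 (not isolated)
Conditions: 7 (1 equiv), 9 (1.3 equiv), Rh2(esp)2 (2 mol %), (R)-TRIP (10 mol %), 5 Å MS, CH2Cl2/EtOAc 5:1, 0 °C, 4 (1.5 equiv) added over 1 h; then TsOH·H2O (1.2 equiv), 0 °C → rt
Reagents that add atoms: none
Why: Proposed new method: Rh2(esp)2 converts 4 into an acceptor carbene, the push–pull α-carbon of 7 attacks it to give iminium enolate 11, and the α-carbon of 11 (as its enol) adds to the exocyclic carbon of quinone methide 10, which the phosphoric acid forms from 9 by loss of water, before a 1,3-proton shift can quench it. The closest known reaction types are the Rh(II)/chiral phosphoric acid three-component trapping of carbene-derived zwitterions and ylides by imines or quinone methides and the C-3-functionalising cyclisation of o-hydroxyaryl enaminones to chromones; their combination with a diazoketone and an in situ quinone methide is not known. The pyranone ring closes by 6-exo-trig addition of the chelated phenol oxygen to the iminium carbon to give 12, in which the amine is expected to stay covalently bound at 0 °C so that it cannot neutralise the chiral acid or bind to rhodium, and TsOH added after the diazoketone is consumed then drives the E1cB loss of dimethylamine as its salt. The one lasting stereocentre is set in the 1,6-addition by the phosphate, which hydrogen-bonds the enol O–H and the quinone-methide carbonyl inside its 3,3'-aryl pocket and so exposes one enol face; the centres at C-2 and C-3 of 12 vanish on elimination and the benzhydryl carbon carries two identical aryl groups. The step needs carbon attack of 7 over O–H insertion, trapping over proton shift, and carbene capture of 7 over its direct alkylation by 10: the enaminone carbon is by far the best nucleophile in the flask and its own phenol is tied to the ketone by a hydrogen bond, the carbene has no β-hydrogen and no C–H bond within reach of a five-membered insertion, the bulky and weakly basic silyl ether oxygen disfavours oxonium-ylide closure to a benzofuranone, and low temperature with a steady carbene flux keeps the slower bimolecular alkylation of 7 in the background.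

**Step 8**
Reactants: 13 (R)-7-benzyloxy-3-{1,1-bis(4-hydroxyphenyl)-3-[4-methoxy-2-(triisopropylsilyloxy)phenyl]-3-oxopropan-2-yl}chromen-4-one
Product: 14 (R)-7-benzyloxy-3-[1-(2-hydroxy-4-methoxyphenyl)-3,3-bis(4-hydroxyphenyl)-1-oxopropan-2-yl]chromen-4-one
Conditions: TBAF (1.2 equiv), AcOH (1.5 equiv), THF, 0 °C
Reagents that add atoms: none
Why: Fluoride cleavage of an aryl silyl ether, fast at 0 °C because a 2-acylphenoxide leaves, with acetic acid buffering the medium so that neither enolisation of the acidic methine nor retro-1,6-addition through a phenoxide should set in.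

**Step 9**
Reactants: 14 (R)-7-benzyloxy-3-[1-(2-hydroxy-4-methoxyphenyl)-3,3-bis(4-hydroxyphenyl)-1-oxopropan-2-yl]chromen-4-one
Product: 15 (R)-7-hydroxy-3-[1-(2-hydroxy-4-methoxyphenyl)-3,3-bis(4-hydroxyphenyl)-1-oxopropan-2-yl]chromen-4-one (target)
Conditions: H2 (1 atm), 10 % Pd/C, EtOAc/EtOH, rt, stopped after uptake of 1 equiv
Reagents that add atoms: none
Why: Catalytic hydrogenolysis of a benzyl aryl ether under neutral conditions leaves the methine configuration untouched, and the hindered trisubstituted chromone C-2/C-3 double bond and the chelated aryl ketone should be reduced much more slowly.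

## Compound list

1 | 2-hydroxy-4-methoxybenzoic acid | COc1ccc(C(=O)O)c(O)c1 | starting material
2 | triisopropylsilyl 4-methoxy-2-(triisopropylsilyloxy)benzoate | COc1ccc(C(=O)O[Si](C(C)C)(C(C)C)C(C)C)c(O[Si](C(C)C)(C(C)C)C(C)C)c1 | intermediate
3 | 4-methoxy-2-(triisopropylsilyloxy)benzoyl chloride | COc1ccc(C(=O)Cl)c(O[Si](C(C)C)(C(C)C)C(C)C)c1 | intermediate
4 | 2-diazo-1-[4-methoxy-2-(triisopropylsilyloxy)phenyl]ethanone | COc1ccc(C(=O)C=[N+]=[N-])c(O[Si](C(C)C)(C(C)C)C(C)C)c1 | intermediate
5 | 2',4'-dihydroxyacetophenone | CC(=O)c1ccc(O)cc1O | starting material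
6 | 1-(4-benzyloxy-2-hydroxyphenyl)ethanone | CC(=O)c1ccc(OCc2ccccc2)cc1O | intermediate
7 | (E)-1-(4-benzyloxy-2-hydroxyphenyl)-3-(dimethylamino)prop-2-en-1-one | CN(C)/C=C/C(=O)c1ccc(OCc2ccccc2)cc1O | intermediate
8 | 4,4'-dihydroxybenzophenone | O=C(c1ccc(O)cc1)c1ccc(O)cc1 | starting material
9 | bis(4-hydroxyphenyl)methanol | OC(c1ccc(O)cc1)c1ccc(O)cc1 | intermediate
10 | 4-(4-hydroxybenzylidene)cyclohexa-2,5-dien-1-one (para-quinone methide, not isolated) | O=C1C=CC(=Cc2ccc(O)cc2)C=C1 | intermediate
11 | iminium enolate from carbene and enaminone (not isolated; α-carbon and enolate geometry undefined) | COc1ccc(C([O-])=CC(C=[N+](C)C)C(=O)c2ccc(OCc3ccccc3)cc2O)c(O[Si](C(C)C)(C(C)C)C(C)C)c1 | intermediate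
12 | 7-benzyloxy-2-(dimethylamino)-3-{(R)-1,1-bis(4-hydroxyphenyl)-3-[4-methoxy-2-(triisopropylsilyloxy)phenyl]-3-oxopropan-2-yl}chroman-4-one (not isolated; C-2 and C-3 undefined) | COc1ccc(C(=O)[C@@H](C2C(N(C)C)Oc3cc(OCc4ccccc4)ccc3C2=O)C(c2ccc(O)cc2)c2ccc(O)cc2)c(O[Si](C(C)C)(C(C)C)C(C)C)c1 | intermediate
13 | (R)-7-benzyloxy-3-{1,1-bis(4-hydroxyphenyl)-3-[4-methoxy-2-(triisopropylsilyloxy)phenyl]-3-oxopropan-2-yl}chromen-4-one | COc1ccc(C(=O)[C@@H](c2coc3cc(OCc4ccccc4)ccc3c2=O)C(c2ccc(O)cc2)c2ccc(O)cc2)c(O[Si](C(C)C)(C(C)C)C(C)C)c1 | intermediate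
14 | (R)-7-benzyloxy-3-[1-(2-hydroxy-4-methoxyphenyl)-3,3-bis(4-hydroxyphenyl)-1-oxopropan-2-yl]chromen-4-one | COc1ccc(C(=O)[C@@H](c2coc3cc(OCc4ccccc4)ccc3c2=O)C(c2ccc(O)cc2)c2ccc(O)cc2)c(O)c1 | intermediate
15 | (R)-7-hydroxy-3-[1-(2-hydroxy-4-methoxyphenyl)-3,3-bis(4-hydroxyphenyl)-1-oxopropan-2-yl]chromen-4-one | COc1ccc(C(=O)[C@@H](c2coc3cc(O)ccc3c2=O)C(c2ccc(O)cc2)c2ccc(O)cc2)c(O)c1 | target

## Step count and risks

Total step count: 9. Longest linear sequence: 6 (steps 1, 2, 3, 7, 8, 9).

**Risk 1 (step 7).** Several processes could defeat the relay: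
- the 1,3-proton shift may outrun the trapping;
- the carbene may insert into phenolic or water O–H bonds;
- the quinone methide may alkylate the enaminone directly;
- the zwitterion may close through its enolate oxygen;
- early release of the amine may switch off the chiral acid;
- facial selectivity may be poor.

The fallback makes the same bonds in separate known operations and obtains the enantiomer by resolution. It sets out from 4 and 7. Rh2(OAc)4 in CH2Cl2 without an electrophile, followed by the TsOH finish, should give the 3-phenacylchromone F1 by the known carbene C–H functionalisation/annulation of o-hydroxyaryl enaminones. TMSOTf/Et3N converts it into the trimethylsilyl enol ether F2. This is alkylated by 9 under a catalytic Lewis acid such as Bi(OTf)3, an SN1-type, Mukaiyama-like substitution of a benzhydrol by a silyl enol ether, to give the racemic adduct F3. Preparative chiral SFC then delivers the (R)-enantiomer, and the route is rejoined at 13.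

**Risk 2 (step 3).** Acylation of TMSCHN2 by the hindered, electron-rich aroyl chloride may be sluggish. Acid may also induce loss of nitrogen with attack of the ortho oxygen during work-up. The fallback builds the diazo group by diazo transfer under basic conditions and sets out from 3. Me2CuLi in Et2O at −78 °C gives the methyl ketone F4. LiHMDS and 2,2,2-trifluoroethyl trifluoroacetate at −78 °C (kept cold to prevent O-to-O silyl migration) give the trifluoroacetylated diketone F5. Deacylative Regitz-type diazo transfer with MsN3, Et3N and water in MeCN rejoins the route at 4.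

**Risk 3 (step 6).** Reduction of the phenoxide-deactivated ketone may be slow. The product may be over-reduced through quinone-methide formation in the basic hydride medium, and it may self-condense on isolation. The fallback masks the phenols during the reduction and sets out from 8. TBSCl and imidazole in DMF give the bis-silyl ketone F6. NaBH4 in MeOH/THF gives the storable bis-silyl benzhydrol F7, which cannot form a quinone methide. TBAF/AcOH at 0 °C, just before use and with no hydride present, rejoins the route at 9.

## Further compounds

F1 | step 7 | 7-benzyloxy-3-{2-[4-methoxy-2-(triisopropylsilyloxy)phenyl]-2-oxoethyl}chromen-4-one | COc1ccc(C(=O)Cc2coc3cc(OCc4ccccc4)ccc3c2=O)c(O[Si](C(C)C)(C(C)C)C(C)C)c1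
F2 | step 7 | trimethylsilyl enol ether of F1 (geometry undefined) | COc1ccc(C(O[Si](C)(C)C)=Cc2coc3cc(OCc4ccccc4)ccc3c2=O)c(O[Si](C(C)C)(C(C)C)C(C)C)c1
F3 | step 7 | racemic 7-benzyloxy-3-{1,1-bis(4-hydroxyphenyl)-3-[4-methoxy-2-(triisopropylsilyloxy)phenyl]-3-oxopropan-2-yl}chromen-4-one | COc1ccc(C(=O)C(c2coc3cc(OCc4ccccc4)ccc3c2=O)C(c2ccc(O)cc2)c2ccc(O)cc2)c(O[Si](C(C)C)(C(C)C)C(C)C)c1
F4 | step 3 | 1-[4-methoxy-2-(triisopropylsilyloxy)phenyl]ethanone | CC(=O)c1ccc(OC)cc1O[Si](C(C)C)(C(C)C)C(C)C
F5 | step 3 | 4,4,4-trifluoro-1-[4-methoxy-2-(triisopropylsilyloxy)phenyl]butane-1,3-dione | COc1ccc(C(=O)CC(=O)C(F)(F)F)c(O[Si](C(C)C)(C(C)C)C(C)C)c1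
F6 | step 6 | bis[4-(tert-butyldimethylsilyloxy)phenyl]methanone | CC(C)(C)[Si](C)(C)Oc1ccc(C(=O)c2ccc(O[Si](C)(C)C(C)(C)C)cc2)cc1
F7 | step 6 | bis[4-(tert-butyldimethylsilyloxy)phenyl]methanol | CC(C)(C)[Si](C)(C)Oc1ccc(C(O)c2ccc(O[Si](C)(C)C(C)(C)C)cc2)cc1
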